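(The earlier runs and the new flask were computed from invented constants, noise included.)

After 1.67 d the substrate in the zeta flask goes on falling, but slowly: it reads 44.2% there and 39.7% at 3.00 d.

the same everywhere: partner 0.152 M

| flask | substrate | remark | time |
|---|---|---|---|
| zeta | 0.19 M (in portions, 2) | the very flask that is asked about, followed so far; portions every 2.0 h |  |
| alpha | 0.095 M (in portions, 2) | run made earlier; portions every 2.0 h |  |
| flask | 0.19 M (in portions, 2) | the portions of substrate follow each other after 2.0 h, the first at the start | 15 d |

| run | time / d | target / % | substrate / % |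
|---|---|---|---|
| zeta | 0.167 | 11.6 | 76.0 |
| zeta | 0.500 | 21.4 | 59.3 |
| zeta | 0.833 | 23.3 | 51.5 |
| zeta | 1.25 | 23.3 | 47.4 |
| zeta | 1.67 | 25.3 | 44.2 |
| zeta | 2.50 | 27.3 | 42.8 |
| zeta | 3.00 | 27.2 | 39.7 |
| alpha | 0.833 | 30.3 | 30.9 |
| alpha | 2.50 | 36.7 | 10.8 |
| alpha | 4.00 | 39.6 | 6.4 |
| alpha | 6.00 | 41.7 | 3.1 |
| alpha | 10.0 | 43.6 | 0 |
| alpha | 12.0 | 44.6 | 1.3 |
| alpha | 15.0 | 45.2 | 0.5 |

(readings scatter by 1 percentage point)

- at 15 d, what has stopped the reaction, if anything has (forward and back rates have come level / it is still moving / the partner has run out first / all of the substrate has reacted)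
- the target standing at 15 d, as a percentage of the substrate charged

Let f be the fractional loss of substrate per day between two readings. Alpha read f = 0.631 d⁻¹ from 0.833 d to 2.50 d, and zeta read 0.0807 d⁻¹ from 1.67 d to 3.00 d, so alpha's f is higher by a factor of 7.82.

One chemist holds that each substrate takes one partner. By 3.00 d zeta has then used 0.115 M and keeps 0.0374 M of partner, so on this view it is a slower alpha and still moving.

The other answers that, on that count, alpha at 2.50 d kept 0.0673 M, a factor of 1.80 over zeta, which is less than the gap in f. She reads the partner as the limiting reagent and supposes it has gone by 3.00 d.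

My own reckoning follows her. Partner used per substrate used is then 1.33, and this ratio is the partner demand m; in the zeta flask substrate should stay near 39.7%.

The forecast sides with her, “Zeta's stall therefore looks like partner depletion”, and its verdict is that the partner has run out first, with target 31%. Its demand is 1.2 where mine is 1.33, and its substrate stops near 33% where mine stops near 39.7%.

In the flask the partner has run out first, with target 28.7%; at 15.0 d it holds substrate 40.5% and partner 0%, which returns m = 1.34.

    substrate + partner → target (k = 0.00720 M⁻¹ min⁻¹)
    target ⇌ isomer of the product (K = 0.360, k = 6.20 × 10⁻⁴ min⁻¹)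
    substrate + 2 partner → side product (k = 0.0630 M⁻² min⁻¹)

Take a neighbouring flask, the same but with 0.048 M of substrate. With m it wants 0.0637 M of partner, less than the 0.152 M charged, so substrate should end first with 58.1% of the partner left. At 15.0 d the neighbouring flask shows substrate 0% and partner 52.7%, so its own demand reads 1.50, higher than m. Partner left over is what the first chemist claimed for zeta, and the neighbouring flask is where that holds. The target in the neighbouring flask stands at 36.9%.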